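**Plan**

1. Retrosynthesis: the four MOM ethers are removed last. Before that, ring C is cut at three bonds (C4a–C4, C4–C3, O1–C2), giving an ortho-iodophenol (ring A), carbon monoxide (C4) and an arylacetylene (C2 and C3, carried on C1' of ring B).
2. Enabling feature: ring C (O1, C2, C3, C4, C4a, C8a) is a vinylogous ester. It is the sum of a phenol oxygen with its ortho carbon, one carbonyl carbon and two alkyne carbons.
3. The C5' prenyl group sits ortho to the 4'-oxygen, whose other ortho carbon C3' bears oxygen. A Claisen shift of a 4'-O-(1,1-dimethylallyl) ether can therefore only end at C5'.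
4. Forward: ring B arm (O-allylation, Claisen, MOM protection, alkyne homologation) and ring A arm (bis-MOM ether, iodination) are built on bought benzene rings. Ring C, the only ring made, closes as the two arms are joined, and acid then frees the phenols.
5. Stereochemistry: the target has no stereocentre, and the prenyl alkene carries two identical methyl groups, so nothing has to be set.

Key step: step 8

Assumption: all four phenols are carried as methoxymethyl ethers, because neither hydrogenolysis of benzyl ethers nor Lewis-acid cleavage of methyl ethers would spare the prenyl group.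

**Route**

Step 1
Reactants: 1 2-methylbut-3-en-2-ol
Product: 2 tert-butyl 2-methylbut-3-en-2-yl carbonate
Conditions: n-BuLi, THF, −78 °C; then Boc2O, −78 °C → rt
Reagents that add atoms: di-tert-butyl dicarbonate (Boc2O), CC(C)(C)OC(=O)OC(=O)OC(C)(C)C
Why: The lithium alkoxide of the tertiary allylic alcohol is acylated on oxygen by Boc2O (carbonate formation by alkoxide acylation), and the low temperature avoids allylic transposition or elimination.

Step 2
Reactants: 3 3,4-dihydroxybenzaldehyde (protocatechualdehyde); 2 tert-butyl 2-methylbut-3-en-2-yl carbonate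
Product: 4 3-hydroxy-4-[(2-methylbut-3-en-2-yl)oxy]benzaldehyde
Conditions: Pd(PPh3)4 (2 mol %), 4 Å MS, THF, 0 °C
Reagents that add atoms: none
Why: Tsuji–Trost decarboxylative O-allylation, in which zerovalent palladium ionises 2 to a 1,1-dimethyl-π-allyl complex, the tert-butoxide set free with CO2 removes only the more acidic 4-OH proton (para to the formyl group), and the phenoxide attacks the more substituted allyl terminus under kinetic control at low temperature to give the tertiary ether.

Step 3
Reactants: 4 3-hydroxy-4-[(2-methylbut-3-en-2-yl)oxy]benzaldehyde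
Product: 6 3,4-dihydroxy-5-(3-methylbut-2-en-1-yl)benzaldehyde, via dienone 5 (not isolated)
Conditions: degassed PhMe, 120 °C, sealed tube, Ar
Reagents that add atoms: none
Why: Aromatic Claisen rearrangement, a [3,3]-sigmatropic shift that inverts the allyl unit so that the 1,1-dimethylallyl ether arrives as a prenyl group at C5, the only ortho carbon that carries hydrogen (C3 bears the hydroxyl), after which dienone 5 enolises to the catechol.

Step 4
Reactants: 6 3,4-dihydroxy-5-(3-methylbut-2-en-1-yl)benzaldehyde
Product: 7 3,4-bis(methoxymethoxy)-5-(3-methylbut-2-en-1-yl)benzaldehyde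
Conditions: MOMCl, iPr2NEt, CH2Cl2, 0 °C → rt
Reagents that add atoms: chloromethyl methyl ether (MOMCl), COCCl
Why: O-alkylation of both phenols with chloromethyl methyl ether and an amine base (MOM acetal formation) masks the acidic hydroxyls before the basic homologation and the palladium step, and the aldehyde and the alkene do not react.

Step 5
Reactants: 7 3,4-bis(methoxymethoxy)-5-(3-methylbut-2-en-1-yl)benzaldehyde; 8 dimethyl (1-diazo-2-oxopropyl)phosphonate
Product: 9 5-ethynyl-1,2-bis(methoxymethoxy)-3-(3-methylbut-2-en-1-yl)benzene
Conditions: K2CO3, MeOH, rt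
Reagents that add atoms: none
Why: Ohira–Bestmann variant of the Seyferth–Gilbert homologation, in which methanolysis of 8 releases the dimethyl (diazomethyl)phosphonate anion, this adds to the non-enolisable aldehyde in a Horner–Wadsworth–Emmons manner, and loss of N2 with a 1,2-hydrogen shift gives the terminal alkyne under conditions that leave the MOM acetals and the prenyl group untouched.

Step 6
Reactants: 10 benzene-1,3,5-triol (phloroglucinol)
Product: 11 3,5-bis(methoxymethoxy)phenol
Conditions: MOMCl (2.0 equiv), iPr2NEt, DMF, 0 °C → rt
Reagents that add atoms: chloromethyl methyl ether (MOMCl), COCCl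
Why: Williamson-type O-alkylation of two of the three equivalent hydroxyls under stoichiometric control, with the amine base keeping the alkylation on oxygen rather than on the ring carbons, the bis ether being separated by chromatography from the mono ether (resubmitted) and the tris ether.

Step 7
Reactants: 11 3,5-bis(methoxymethoxy)phenol
Product: 12 2-iodo-3,5-bis(methoxymethoxy)phenol
Conditions: I2 (1.0 equiv), NaHCO3, THF/H2O, 0 °C
Reagents that add atoms: iodine, II
Why: Electrophilic aromatic iodination of the phenoxide of 11, which should take place at one of the two equivalent carbons next to the free hydroxyl rather than at the more crowded carbon flanked by two MOM ethers, with one equivalent of iodine limiting double iodination.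

Step 8
Reactants: 9 5-ethynyl-1,2-bis(methoxymethoxy)-3-(3-methylbut-2-en-1-yl)benzene; 12 2-iodo-3,5-bis(methoxymethoxy)phenol; 13 carbon monoxide
Product: 16 2-[3,4-bis(methoxymethoxy)-5-(3-methylbut-2-en-1-yl)phenyl]-5,7-bis(methoxymethoxy)-4H-chromen-4-one, via ynone 14 (not isolated), via enaminone 15 (not isolated)
Conditions: PdCl2(dppf) (5 mol %), CO (20 atm), Et2NH, 120 °C
Reagents that add atoms: none
Why: Zerovalent palladium inserts into the C–I bond of 12, CO inserts to give an aroylpalladium species, and coupling with the amine-deprotonated alkyne 9 gives ynone 14 (carbonylative Sonogashira coupling), which forms C4a–C4 and C4–C3. Diethylamine then adds to the ynone in conjugate fashion to give enaminone 15, and the ortho phenol oxygen displaces the amine at C2 by addition–elimination, which forms O1–C2. The closest known reaction type is the palladium-catalysed carbonylative annulation of ortho-iodophenols with terminal arylacetylenes in a secondary amine to give flavones. Ring C is the only ring closed, in a net 6-endo mode at the alkyne-derived carbon C2, and no stereocentre is created. The step needs CO insertion to outrun direct alkyne coupling (which would lead to a 2-arylbenzofuran) and six-ring closure to outrun 5-exo attack at the carbon that becomes C3 (aurone); the CO pressure and the electron-rich aryl–palladium bond secure the first, and the amine adduct 15, whose electrophilic carbon is C2, secures the second. The MOM acetals and the trisubstituted alkene are inert to zerovalent palladium, CO and the amine.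

Step 9
Reactants: 16 2-[3,4-bis(methoxymethoxy)-5-(3-methylbut-2-en-1-yl)phenyl]-5,7-bis(methoxymethoxy)-4H-chromen-4-one
Product: 17 uralenin
Conditions: 3 M aq HCl, MeOH, 50 °C, stopped at full conversion
Reagents that add atoms: none
Why: Acid-catalysed transacetalisation of the four MOM acetals to methanol (acetal cleavage) frees the phenols, and the dilute acid and moderate temperature are chosen so that the 4'-OH does not add across the prenyl alkene to form a 2,2-dimethylchroman.

**Compound list**

1 | 2-methylbut-3-en-2-ol | C=CC(C)(C)O | starting material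
2 | tert-butyl 2-methylbut-3-en-2-yl carbonate | C=CC(C)(C)OC(=O)OC(C)(C)C | intermediate
3 | 3,4-dihydroxybenzaldehyde (protocatechualdehyde) | O=Cc1ccc(O)c(O)c1 | starting material
4 | 3-hydroxy-4-[(2-methylbut-3-en-2-yl)oxy]benzaldehyde | C=CC(C)(C)Oc1ccc(C=O)cc1O | intermediate
5 | 4-formyl-2-hydroxy-6-(3-methylbut-2-en-1-yl)cyclohexa-2,4-dien-1-one (racemic, formed in the flask) | O=CC1=CC(CC=C(C)C)C(=O)C(O)=C1 | intermediate
6 | 3,4-dihydroxy-5-(3-methylbut-2-en-1-yl)benzaldehyde | CC(C)=CCc1cc(C=O)cc(O)c1O | intermediate
7 | 3,4-bis(methoxymethoxy)-5-(3-methylbut-2-en-1-yl)benzaldehyde | CC(C)=CCc1cc(C=O)cc(OCOC)c1OCOC | intermediate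
8 | dimethyl (1-diazo-2-oxopropyl)phosphonate | CC(=O)C(=[N+]=[N-])P(=O)(OC)OC | starting material
9 | 5-ethynyl-1,2-bis(methoxymethoxy)-3-(3-methylbut-2-en-1-yl)benzene | CC(C)=CCc1cc(C#C)cc(OCOC)c1OCOC | intermediate
10 | benzene-1,3,5-triol (phloroglucinol) | Oc1cc(O)cc(O)c1 | starting material
11 | 3,5-bis(methoxymethoxy)phenol | COCOc1cc(O)cc(OCOC)c1 | intermediate
12 | 2-iodo-3,5-bis(methoxymethoxy)phenol | COCOc1cc(O)c(I)c(OCOC)c1 | intermediate
13 | carbon monoxide | [C-]#[O+] | starting material
14 | 3-[3,4-bis(methoxymethoxy)-5-(3-methylbut-2-en-1-yl)phenyl]-1-[2-hydroxy-4,6-bis(methoxymethoxy)phenyl]prop-2-yn-1-one (formed in the flask) | CC(C)=CCc1cc(C#CC(=O)c2c(O)cc(OCOC)cc2OCOC)cc(OCOC)c1OCOC | intermediate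
15 | (E)-3-[3,4-bis(methoxymethoxy)-5-(3-methylbut-2-en-1-yl)phenyl]-3-(diethylamino)-1-[2-hydroxy-4,6-bis(methoxymethoxy)phenyl]prop-2-en-1-one (formed in the flask; drawn E, the geometry is lost on ring closure) | CCN(CC)/C(=C/C(=O)c1c(O)cc(OCOC)cc1OCOC)c1cc(CC=C(C)C)c(OCOC)c(OCOC)c1 | intermediate
16 | 2-[3,4-bis(methoxymethoxy)-5-(3-methylbut-2-en-1-yl)phenyl]-5,7-bis(methoxymethoxy)-4H-chromen-4-one | CC(C)=CCc1cc(-c2cc(=O)c3c(OCOC)cc(OCOC)cc3o2)cc(OCOC)c1OCOC | intermediate
17 | uralenin, 2-[3,4-dihydroxy-5-(3-methylbut-2-en-1-yl)phenyl]-5,7-dihydroxy-4H-chromen-4-one | CC(C)=CCc1cc(-c2cc(=O)c3c(O)cc(O)cc3o2)cc(O)c1O | target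

**Step count and risks**

Total step count: 9.
Longest linear sequence: 7 steps (steps 1, 2, 3, 4, 5, 8, 9).

Steps most likely to fail:

Step 8. Oxidative addition may be slow at the iodide, which is flanked by a hydroxyl and a MOM ether. The alkyne could then couple without CO uptake, or the ynone could close in the five-ring sense. The fallback sets out from phenol 11 and alkyne 9 and avoids palladium and CO. Phenol 11 is formylated with MgCl2, Et3N and paraformaldehyde in MeCN at reflux; the magnesium phenoxide directs the formyl group only to a carbon next to the hydroxyl, giving 2-hydroxy-4,6-bis(methoxymethoxy)benzaldehyde F1. Its sodium phenoxide (NaH, THF, 0 °C) is treated with the lithium acetylide of 9 (n-BuLi, THF, −78 °C) to give the racemic propargylic alcohol 3-[3,4-bis(methoxymethoxy)-5-(3-methylbut-2-en-1-yl)phenyl]-1-[2-hydroxy-4,6-bis(methoxymethoxy)phenyl]prop-2-yn-1-ol F2. Oxidation with MnO2 in CH2Cl2 should give ynone 14, where the fallback comes back to the route. Et2NH in EtOH at reflux then closes 14 through enaminone 15 to 16.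

Step 2. Site selectivity between the two hydroxyls may be lost, giving the 3-O ether or the bis ether, and the tertiary ether may isomerise to the linear prenyl ether. The fallback sets out from 3 and differentiates the two oxygens before the allylation. The dianion of 3 (NaH, 2.1 equiv, DMF, 0 °C) is alkylated with one equivalent of MOMCl at the more nucleophilic 3-phenoxide to give 4-hydroxy-3-(methoxymethoxy)benzaldehyde F3. Its single phenol is allylated with carbonate 2 and Pd(PPh3)4 in THF at 0 °C to give 3-(methoxymethoxy)-4-[(2-methylbut-3-en-2-yl)oxy]benzaldehyde F4. Heating in PhMe at 120 °C should pass through 4-formyl-2-(methoxymethoxy)-6-(3-methylbut-2-en-1-yl)cyclohexa-2,4-dien-1-one F5 to 4-hydroxy-3-(methoxymethoxy)-5-(3-methylbut-2-en-1-yl)benzaldehyde F6. MOMCl and iPr2NEt in CH2Cl2 then give 7, where the fallback comes back to the route.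

Step 7. Iodination may occur at the carbon between the two MOM ethers, or twice. The fallback sets out from phloroglucinol 10 and places the iodine before the symmetry is broken. I2 (1.0 equiv) and NaHCO3 in THF/H2O at 0 °C should give 2-iodobenzene-1,3,5-triol F7, in which the site of iodination cannot be wrong because the three ring CH positions of 10 are equivalent. MOMCl (2.0 equiv) and iPr2NEt in DMF then etherify the hydroxyl para to iodine and one of the two hindered ortho hydroxyls. Two of the three possible bis-etherifications give this same compound, which is 12, where the fallback comes back to the route.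

Further compounds
F1 | step 8 | 2-hydroxy-4,6-bis(methoxymethoxy)benzaldehyde | COCOc1cc(O)c(C=O)c(OCOC)c1
F2 | step 8 | 3-[3,4-bis(methoxymethoxy)-5-(3-methylbut-2-en-1-yl)phenyl]-1-[2-hydroxy-4,6-bis(methoxymethoxy)phenyl]prop-2-yn-1-ol (racemic) | CC(C)=CCc1cc(C#CC(O)c2c(O)cc(OCOC)cc2OCOC)cc(OCOC)c1OCOC
F3 | step 2 | 4-hydroxy-3-(methoxymethoxy)benzaldehyde | COCOc1cc(C=O)ccc1O
F4 | step 2 | 3-(methoxymethoxy)-4-[(2-methylbut-3-en-2-yl)oxy]benzaldehyde | C=CC(C)(C)Oc1ccc(C=O)cc1OCOC
F5 | step 2 | 4-formyl-2-(methoxymethoxy)-6-(3-methylbut-2-en-1-yl)cyclohexa-2,4-dien-1-one (racemic, formed in the flask) | O=CC1=CC(CC=C(C)C)C(=O)C(OCOC)=C1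
F6 | step 2 | 4-hydroxy-3-(methoxymethoxy)-5-(3-methylbut-2-en-1-yl)benzaldehyde | CC(C)=CCc1cc(C=O)cc(OCOC)c1O
F7 | step 7 | 2-iodobenzene-1,3,5-triol | Oc1cc(O)c(I)c(O)c1
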